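## Retrosynthetic overview

1. Oxonane ring last: the C6–C7 bond is closed by an intramolecular Nozaki–Hiyama–Kishi reaction of aldehyde/vinyl triflate 32; C6 butyrylation and C11 desilylation finish the synthesis.
2. ε-Lactone third: the C16 acid opens a C3–C4 epoxide at C3 with inversion, which also frees C4–OH for the octanoate; C15 comes from hydroboration of the isopropenyl group.
3. Tetrahydrofuran second: a C10 radical closes 5-exo onto a β-alkoxyacrylate carried on O–C2 (C9–C10 bond; sets C9 and C10).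
4. Key C1–C2 bond: intermolecular anti-aldol addition of the boron enolate of ketone 5 to epoxy aldehyde 13, joining the two fragments.
5. Cyclohexane from (R)-carvone (C11–O by nucleophilic epoxidation); the C2–C6 piece from propane-1,3-diol by Still–Gennari olefination and Sharpless epoxidation.

Assumption: the target is taken exactly as drawn, (1S,2S,3S,4R,6R,9S,10R,11R,14R,15R) in eunicellane numbering (C17 = 15-Me, C18 = 3-Me, C19 = 7-methylene carbon, C20 = 11-Me); these locants are used for all intermediates.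

## Route

Step 1
Reactants: 1 (R)-(−)-carvone
Product: 2 (1R,4R,6R)-1-methyl-4-(prop-1-en-2-yl)-7-oxabicyclo[4.1.0]heptan-2-one
Conditions: 30% H2O2, NaOH (cat.), MeOH, 0 °C
Reagents that add atoms: hydrogen peroxide, OO
Why: Weitz–Scheffer nucleophilic epoxidation touches only the enone, and hydroperoxide adds axially to the β-carbon anti to the isopropenyl group, so the future C11–O bond is trans to the C14 side chain.

Step 2
Reactants: 2 carvone epoxide
Product: 3 (1R,4R)-1-methyl-4-(prop-1-en-2-yl)cyclohexane-1,2-diol (secondary carbinol = C10 as an epimer mixture)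
Conditions: LiAlH4, THF, 0 °C → rt; H2O/NaOH work-up
Reagents that add atoms: none
Why: hydride reduces the ketone and opens the epoxide by SN2 attack at its secondary carbon (C12), leaving the tertiary C11–O bond untouched; the carbinol epimers converge in step 3.

Step 3
Reactants: 3 diol
Product: 4 (2R,5R)-2-hydroxy-2-methyl-5-(prop-1-en-2-yl)cyclohexan-1-one
Conditions: 2-iodoxybenzoic acid, DMSO, rt
Reagents that add atoms: none
Why: 2-iodoxybenzoic acid oxidises the secondary alcohol of a 1,2-diol to the α-ketol without glycol cleavage, and the tertiary alcohol cannot react.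

Step 4
Reactants: 4 ketol
Product: 5 (2R,5R)-2-methyl-5-(prop-1-en-2-yl)-2-(triethylsilyloxy)cyclohexan-1-one
Conditions: Et3SiOTf, 2,6-lutidine, CH2Cl2, −78 → 0 °C
Reagents that add atoms: triethylsilyl trifluoromethanesulfonate, CC[Si](CC)(CC)OS(=O)(=O)C(F)(F)F
Why: silyl triflate silylation is the standard way to protect a hindered tertiary alcohol, and the ketone is left with one enolisable side only (C1).

Step 5
Reactants: 6 propane-1,3-diol
Product: 8 3-[(4-methoxybenzyl)oxy]propan-1-ol, via sodium 3-hydroxypropan-1-olate 7 (not isolated)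
Conditions: NaH (1 equiv), THF, 0 °C; 4-methoxybenzyl chloride, Bu4NI (cat.), rt (diol in excess)
Reagents that add atoms: 4-methoxybenzyl chloride, COc1ccc(CCl)cc1; sodium hydride, [Na+].[H-] (sodium stays only in 7)
Why: Williamson etherification of the mono-alkoxide of an excess of the symmetric diol gives the mono-ether.

Step 6
Reactants: 8 mono-PMB ether
Product: 9 3-[(4-methoxybenzyl)oxy]propanal
Conditions: TEMPO (cat.), PhI(OAc)2, CH2Cl2, rt
Reagents that add atoms: none
Why: oxoammonium (TEMPO) oxidation stops cleanly at the aldehyde.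

Step 7
Reactants: 9 aldehyde
Product: 10 ethyl (2Z)-5-[(4-methoxybenzyl)oxy]-2-methylpent-2-enoate
Conditions: ethyl 2-[bis(2,2,2-trifluoroethoxy)phosphoryl]propanoate, KN(SiMe3)2, 18-crown-6, THF, −78 °C
Reagents that add atoms: ethyl 2-[bis(2,2,2-trifluoroethoxy)phosphoryl]propanoate, CCOC(=O)C(C)P(=O)(OCC(F)(F)F)OCC(F)(F)F
Why: Still–Gennari olefination: the electron-poor phosphonate eliminates from the kinetic adduct before equilibration, giving the (Z)-trisubstituted enoate.

Step 8
Reactants: 10 (Z)-enoate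
Product: 11 (2Z)-5-[(4-methoxybenzyl)oxy]-2-methylpent-2-en-1-ol
Conditions: iBu2AlH (2.2 equiv), CH2Cl2, −78 °C; Rochelle salt
Reagents that add atoms: none
Why: 1,2-reduction of the enoate to the allylic alcohol keeps the alkene geometry.

Step 9
Reactants: 11 (Z)-allylic alcohol
Product: 12 [(2S,3R)-3-{2-[(4-methoxybenzyl)oxy]ethyl}-2-methyloxiran-2-yl]methanol
Conditions: Ti(OiPr)4 (10 mol %), L-(+)-diethyl tartrate (12 mol %), t-BuOOH, 4 Å sieves, CH2Cl2, −20 °C
Reagents that add atoms: tert-butyl hydroperoxide, CC(C)(C)OO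
Why: Sharpless asymmetric epoxidation; L-(+)-tartrate delivers oxygen to the face that gives the (2S,3R) cis-epoxide (same sense as nerol), fixing C3 (pre-inversion) and C4.

Step 10
Reactants: 12 epoxy alcohol
Product: 13 (2R,3R)-3-{2-[(4-methoxybenzyl)oxy]ethyl}-2-methyloxirane-2-carbaldehyde
Conditions: TEMPO (cat.), PhI(OAc)2, CH2Cl2, rt
Reagents that add atoms: none
Why: oxoammonium oxidation gives the epoxy aldehyde, whose quaternary α-carbon cannot epimerise or enolise.

Step 11
Reactants: 5 silyloxy ketone; 13 epoxy aldehyde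
Product: 16 anti-aldol adduct (β-hydroxy ketone), via dicyclohexylboron enolate 14 (not isolated), via dicyclohexylboron aldolate 15 (not isolated)
Conditions: Cy2BCl, Et3N, Et2O, −78 → 0 °C; 13, −78 → −20 °C; MeOH, pH 7 buffer, H2O2, 0 °C
Reagents that add atoms: chlorodicyclohexylborane, ClB(C1CCCCC1)C1CCCCC1 (boron and cyclohexyl groups stay only in 14 and 15)
Why: boron aldol addition through a Zimmerman–Traxler chair: the ring-locked E(O)-enolate gives the 1,2-anti adduct, the aldehyde adds to the enolate face trans to the neighbouring C14 isopropenyl group, and attack anti to the epoxide C–O bond from the methyl side (Felkin–Anh/Cornforth) is the matched sense, so C1 and C2 are set as in the target.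

Step 12
Reactants: 16 aldol adduct
Product: 17 (E)-β-alkoxyacrylate (C2–O–CH=CH–CO2Et)
Conditions: ethyl propiolate, N-methylmorpholine, CH2Cl2, rt
Reagents that add atoms: ethyl propiolate, C#CC(=O)OCC
Why: amine-catalysed oxa-Michael addition of the C2 hydroxyl to the ynoate gives the (E)-β-alkoxyacrylate under conditions too mild for retro-aldol or Payne rearrangement.

Step 13
Reactants: 17 keto acrylate
Product: 18 C10 alcohol (C10 epimers)
Conditions: NaBH4, EtOH/THF, 0 °C → rt
Reagents that add atoms: none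
Why: borohydride reduces the ketone much faster than the vinylogous carbonate, and the new carbinol centre is erased in step 15, so both epimers are used.

Step 14
Reactants: 18 alcohol
Product: 19 C10 O-(imidazol-1-ylthiocarbonyl) derivative
Conditions: 1,1'-thiocarbonyldiimidazole, DMAP (cat.), toluene, 90 °C
Reagents that add atoms: 1,1'-thiocarbonyldiimidazole, S=C(n1ccnc1)n1ccnc1
Why: thiocarbonylation of the hindered secondary alcohol under non-basic conditions gives a Barton–McCombie radical precursor without alkoxide addition to the acrylate.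

Step 15
Reactants: 19 thiocarbonyl derivative
Product: 20 cis-fused hexahydroisobenzofuran ethyl ester (C9–CH2CO2Et)
Conditions: Bu3SnH (syringe pump), AIBN (cat.), toluene, 110 °C, 0.01 M
Reagents that add atoms: none
Why: Barton–McCombie C–O homolysis gives the C10 radical, which closes 5-exo-trig onto the β-alkoxyacrylate; the three-atom tether on C1 forces the cis ring fusion (H10 cis to H1) and the chair-like transition state with the C2 substituent pseudo-equatorial gives the 2,5-cis tetrahydrofuran (C9).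

Step 16
Reactants: 20 ethyl ester
Product: 21 Weinreb amide (C9–CH2–CON(OMe)Me)
Conditions: MeNHOMe·HCl, iPrMgCl, THF, −20 °C
Reagents that add atoms: N,O-dimethylhydroxylamine hydrochloride, CNOC.Cl
Why: the magnesium amide converts the ester directly into the Weinreb amide at low temperature, where the epoxide and the β-alkoxy ester do not react.

Step 17
Reactants: 21 Weinreb amide
Product: 22 methyl ketone (C9–CH2–CO–CH3)
Conditions: MeMgBr, THF, −78 → 0 °C; aq NH4Cl
Reagents that add atoms: methylmagnesium bromide, C[Mg]Br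
Why: Grignard addition to a Weinreb amide stops at the ketone because the chelated adduct survives until work-up; this methyl group becomes C19.

Step 18
Reactants: 22 methyl ketone
Product: 24 vinyl triflate (C7–OTf and C7=C19H2), via potassium enolate 23 (not isolated)
Conditions: KN(SiMe3)2, THF, −78 °C; PhNTf2, −78 → 0 °C
Reagents that add atoms: N-phenylbis(trifluoromethanesulfonimide), O=S(=O)(N(c1ccccc1)S(=O)(=O)C(F)(F)F)C(F)(F)F; KN(SiMe3)2, C[Si](C)(C)[N-][Si](C)(C)C.[K+] (potassium stays only in 23)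
Why: kinetic deprotonation of the methyl group and O-triflation give the terminal enol triflate and avoid the internal enolate that could eliminate the C9–O bond.

Step 19
Reactants: 24 vinyl triflate
Product: 26 C16 primary alcohol (15R), via B-alkyl-9-BBN adduct 25 (not isolated)
Conditions: 9-BBN, THF, 0 °C → rt; NaBO3·4H2O, H2O, rt
Reagents that add atoms: 9-borabicyclo[3.3.1]nonane, B1C2CCCC1CCC2 (boron stays only in 25); sodium perborate, [Na+].[Na+].O[B-]1(O)OO[B-](O)(O)OO1 (one oxygen)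
Why: Brown hydroboration–oxidation of the electron-rich isopropenyl group (the enol triflate is inert to 9-BBN); with H14 eclipsing the alkene the borane adds anti to the larger allylic branch C1 (Houk/Still model), which gives 15R.

Step 20
Reactants: 26 primary alcohol
Product: 28 C16 carboxylic acid, via C16 aldehyde 27 (not isolated)
Conditions: TEMPO (cat.), PhI(OAc)2 (2.2 equiv), MeCN/pH 7 buffer, 0 °C → rt
Reagents that add atoms: water, O
Why: oxoammonium oxidation in the presence of water takes the primary alcohol through the aldehyde hydrate to the acid without epimerising C15 or touching the PMB ether.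

Step 21
Reactants: 28 epoxy acid
Product: 29 ε-lactone (C16–O–C3) carrying the free C4 hydroxyl
Conditions: camphorsulfonic acid (10 mol %), CH2Cl2, 0 °C
Reagents that add atoms: none
Why: acid-catalysed 7-exo-tet opening of the trisubstituted epoxide by the carboxylic acid at the tertiary carbon C3 proceeds with inversion at C3 and retention at C4, giving both as in the target, while the C11 silyl ether blocks a competing 6-exo attack.

Step 22
Reactants: 29 hydroxy lactone
Product: 30 C4 octanoate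
Conditions: octanoyl chloride, pyridine, DMAP (cat.), CH2Cl2, 0 °C → rt
Reagents that add atoms: octanoyl chloride, CCCCCCCC(=O)Cl
Why: DMAP-catalysed acylation of the only free hydroxyl installs the octanoate before the second secondary alcohol exists.

Step 23
Reactants: 30 PMB ether
Product: 31 C6 primary alcohol
Conditions: DDQ, CH2Cl2/pH 7 buffer, 0 °C
Reagents that add atoms: none
Why: oxidative cleavage of the 4-methoxybenzyl ether with DDQ leaves the esters, the lactone, the silyl ether and the enol triflate alone.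

Step 24
Reactants: 31 primary alcohol
Product: 32 C6 aldehyde
Conditions: TEMPO (cat.), PhI(OAc)2, CH2Cl2, rt
Reagents that add atoms: none
Why: neutral oxoammonium oxidation gives the β-acyloxy aldehyde without base-induced loss of the octanoate.

Step 25
Reactants: 32 aldehyde/vinyl triflate
Product: 33 oxonane allylic alcohol (6R-OH; C7 exocyclic methylene; 11-O-SiEt3)
Conditions: CrCl2 (8 equiv), NiCl2 (2 mol %), DMSO, rt, 0.003 M
Reagents that add atoms: none
Why: intramolecular Nozaki–Hiyama–Kishi reaction forms C6–C7 chemoselectively at the aldehyde and delivers the 1,1-disubstituted alkene and the C6 carbinol in one step; the 6R carbinol is expected from addition to the less hindered aldehyde face in the ring-closing conformer.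

Step 26
Reactants: 33 allylic alcohol
Product: 34 11-O-triethylsilyl derivative of the target
Conditions: butanoic anhydride, Et3N, DMAP (cat.), CH2Cl2, 0 °C
Reagents that add atoms: butanoic anhydride, CCCC(=O)OC(=O)CCC
Why: DMAP-catalysed acylation of the only free (secondary allylic) hydroxyl gives the C6 butyrate.

Step 27
Reactants: 34 silyl ether
Product: 35 target
Conditions: HF·pyridine, pyridine, THF, 0 °C → rt
Reagents that add atoms: none
Why: buffered fluoride desilylation frees the tertiary C11 alcohol without touching the esters, the lactone or the allylic butyrate.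

## Compound list

1 | (R)-(−)-carvone | C=C(C)[C@@H]1CC=C(C)C(=O)C1 | starting material
2 | (1R,4R,6R)-1-methyl-4-(prop-1-en-2-yl)-7-oxabicyclo[4.1.0]heptan-2-one | C=C(C)[C@@H]1C[C@H]2O[C@@]2(C)C(=O)C1 | intermediate
3 | (1R,4R)-1-methyl-4-(prop-1-en-2-yl)cyclohexane-1,2-diol (C2 epimers) | C=C(C)[C@@H]1CC[C@@](C)(O)C(O)C1 | intermediate
4 | (2R,5R)-2-hydroxy-2-methyl-5-(prop-1-en-2-yl)cyclohexan-1-one | C=C(C)[C@@H]1CC[C@@](C)(O)C(=O)C1 | intermediate
5 | (2R,5R)-2-methyl-5-(prop-1-en-2-yl)-2-(triethylsilyloxy)cyclohexan-1-one | C=C(C)[C@@H]1CC[C@@](C)(O[Si](CC)(CC)CC)C(=O)C1 | intermediate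
6 | propane-1,3-diol | OCCCO | starting material
7 | sodium 3-hydroxypropan-1-olate | [Na+].[O-]CCCO | intermediate
8 | 3-[(4-methoxybenzyl)oxy]propan-1-ol | COc1ccc(COCCCO)cc1 | intermediate
9 | 3-[(4-methoxybenzyl)oxy]propanal | COc1ccc(COCCC=O)cc1 | intermediate
10 | ethyl (2Z)-5-[(4-methoxybenzyl)oxy]-2-methylpent-2-enoate | CCOC(=O)/C(C)=C\CCOCc1ccc(OC)cc1 | intermediate
11 | (2Z)-5-[(4-methoxybenzyl)oxy]-2-methylpent-2-en-1-ol | OC/C(C)=C\CCOCc1ccc(OC)cc1 | intermediate
12 | [(2S,3R)-3-{2-[(4-methoxybenzyl)oxy]ethyl}-2-methyloxiran-2-yl]methanol | OC[C@]1(C)O[C@@H]1CCOCc1ccc(OC)cc1 | intermediate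
13 | (2R,3R)-3-{2-[(4-methoxybenzyl)oxy]ethyl}-2-methyloxirane-2-carbaldehyde | O=C[C@]1(C)O[C@@H]1CCOCc1ccc(OC)cc1 | intermediate
14 | dicyclohexylboron enolate of 5 (C10–O–B, C10=C1) | C=C(C)[C@@H]1CC[C@@](C)(O[Si](CC)(CC)CC)C(OB(C2CCCCC2)C2CCCCC2)=C1 | intermediate
15 | dicyclohexylboron aldolate (C2–O–B) | C1CCCCC1B(C2CCCCC2)O[C@H]([C@]3(C)O[C@@H]3CCOCc4ccc(OC)cc4)[C@H]5[C@@H](CC[C@@](C)(O[Si](CC)(CC)CC)C5=O)C(C)=C | intermediate
16 | anti-aldol adduct: ketone 5 carrying at C1 (trans to isopropenyl) the C2 carbinol bonded to the cis-epoxide C3–C4 (C1/C2 anti) | O[C@H]([C@]1(C)O[C@@H]1CCOCc2ccc(OC)cc2)[C@H]3[C@@H](CC[C@@](C)(O[Si](CC)(CC)CC)C3=O)C(C)=C | intermediate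
17 | (E)-β-alkoxyacrylate of 16 | CCOC(=O)/C=C/O[C@H]([C@]1(C)O[C@@H]1CCOCc2ccc(OC)cc2)[C@H]3[C@@H](CC[C@@](C)(O[Si](CC)(CC)CC)C3=O)C(C)=C | intermediate
18 | C10 alcohol of 17 (C10 epimers) | CCOC(=O)/C=C/O[C@H]([C@]1(C)O[C@@H]1CCOCc2ccc(OC)cc2)[C@H]3[C@@H](CC[C@@](C)(O[Si](CC)(CC)CC)C3O)C(C)=C | intermediate
19 | C10 O-(imidazol-1-ylthiocarbonyl) derivative of 18 (C10 epimers) | CCOC(=O)/C=C/O[C@H]([C@]1(C)O[C@@H]1CCOCc2ccc(OC)cc2)[C@H]3[C@@H](CC[C@@](C)(O[Si](CC)(CC)CC)C3OC(=S)n4ccnc4)C(C)=C | intermediate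
20 | cis-fused hexahydroisobenzofuran ethyl ester (C9–CH2CO2Et; C2 and C9 side chains cis; C3–C4 epoxide; 11-OSiEt3; 14-isopropenyl) | CCOC(=O)C[C@@H]1O[C@H]([C@]2(C)O[C@@H]2CCOCc3ccc(OC)cc3)[C@H]4[C@@H](CC[C@@](C)(O[Si](CC)(CC)CC)[C@H]41)C(C)=C | intermediate
21 | Weinreb amide of 20 | CON(C)C(=O)C[C@@H]1O[C@H]([C@]2(C)O[C@@H]2CCOCc3ccc(OC)cc3)[C@H]4[C@@H](CC[C@@](C)(O[Si](CC)(CC)CC)[C@H]41)C(C)=C | intermediate
22 | methyl ketone (C9–CH2–CO–CH3) | CC(=O)C[C@@H]1O[C@H]([C@]2(C)O[C@@H]2CCOCc3ccc(OC)cc3)[C@H]4[C@@H](CC[C@@](C)(O[Si](CC)(CC)CC)[C@H]41)C(C)=C | intermediate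
23 | terminal potassium enolate of 22 | [K+].C=C([O-])C[C@@H]1O[C@H]([C@]2(C)O[C@@H]2CCOCc3ccc(OC)cc3)[C@H]4[C@@H](CC[C@@](C)(O[Si](CC)(CC)CC)[C@H]41)C(C)=C | intermediate
24 | vinyl triflate (C7–OTf, C7=C19H2) | C=C(OS(=O)(=O)C(F)(F)F)C[C@@H]1O[C@H]([C@]2(C)O[C@@H]2CCOCc3ccc(OC)cc3)[C@H]4[C@@H](CC[C@@](C)(O[Si](CC)(CC)CC)[C@H]41)C(C)=C | intermediate
25 | B-alkyl-9-BBN adduct of 24 (boron on C16; 15S) | C=C(OS(=O)(=O)C(F)(F)F)C[C@@H]1O[C@H]([C@]2(C)O[C@@H]2CCOCc3ccc(OC)cc3)[C@H]4[C@@H](CC[C@@](C)(O[Si](CC)(CC)CC)[C@H]41)[C@@H](C)CB5C6CCCC5CCC6 | intermediate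
26 | C16 primary alcohol (15R) | C=C(OS(=O)(=O)C(F)(F)F)C[C@@H]1O[C@H]([C@]2(C)O[C@@H]2CCOCc3ccc(OC)cc3)[C@H]4[C@@H](CC[C@@](C)(O[Si](CC)(CC)CC)[C@H]41)[C@@H](C)CO | intermediate
27 | C16 aldehyde | C=C(OS(=O)(=O)C(F)(F)F)C[C@@H]1O[C@H]([C@]2(C)O[C@@H]2CCOCc3ccc(OC)cc3)[C@H]4[C@@H](CC[C@@](C)(O[Si](CC)(CC)CC)[C@H]41)[C@@H](C)C=O | intermediate
28 | C16 carboxylic acid with intact C3–C4 epoxide | C=C(OS(=O)(=O)C(F)(F)F)C[C@@H]1O[C@H]([C@]2(C)O[C@@H]2CCOCc3ccc(OC)cc3)[C@H]4[C@@H](CC[C@@](C)(O[Si](CC)(CC)CC)[C@H]41)[C@@H](C)C(=O)O | intermediate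
29 | ε-lactone (C16–O–C3) with free 4-OH | C=C(OS(=O)(=O)C(F)(F)F)C[C@@H]1O[C@H]2[C@H]3[C@@H](CC[C@@](C)(O[Si](CC)(CC)CC)[C@H]31)[C@@H](C)C(=O)O[C@@]2(C)[C@H](O)CCOCc4ccc(OC)cc4 | intermediate
30 | C4 octanoate of 29 | C=C(OS(=O)(=O)C(F)(F)F)C[C@@H]1O[C@H]2[C@H]3[C@@H](CC[C@@](C)(O[Si](CC)(CC)CC)[C@H]31)[C@@H](C)C(=O)O[C@@]2(C)[C@H](OC(=O)CCCCCCC)CCOCc4ccc(OC)cc4 | intermediate
31 | C6 primary alcohol | C=C(OS(=O)(=O)C(F)(F)F)C[C@@H]1O[C@H]2[C@H]3[C@@H](CC[C@@](C)(O[Si](CC)(CC)CC)[C@H]31)[C@@H](C)C(=O)O[C@@]2(C)[C@H](OC(=O)CCCCCCC)CCO | intermediate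
32 | C6 aldehyde | C=C(OS(=O)(=O)C(F)(F)F)C[C@@H]1O[C@H]2[C@H]3[C@@H](CC[C@@](C)(O[Si](CC)(CC)CC)[C@H]31)[C@@H](C)C(=O)O[C@@]2(C)[C@H](OC(=O)CCCCCCC)CC=O | intermediate
33 | oxonane allylic alcohol (6R-OH; 7-methylene; 11-O-SiEt3) | C=C1C[C@@H]2O[C@H]3[C@H]4[C@@H](CC[C@@](C)(O[Si](CC)(CC)CC)[C@H]42)[C@@H](C)C(=O)O[C@@]3(C)[C@H](OC(=O)CCCCCCC)C[C@H]1O | intermediate
34 | 11-O-triethylsilyl derivative of the target | C=C1C[C@@H]2O[C@H]3[C@H]4[C@@H](CC[C@@](C)(O[Si](CC)(CC)CC)[C@H]42)[C@@H](C)C(=O)O[C@@]3(C)[C@H](OC(=O)CCCCCCC)C[C@H]1OC(=O)CCC | intermediate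
35 | target | C=C1C[C@@H]2O[C@H]3[C@H]4[C@@H](CC[C@@](C)(O)[C@H]42)[C@@H](C)C(=O)O[C@@]3(C)[C@H](OC(=O)CCCCCCC)C[C@H]1OC(=O)CCC | target

## Step count and risks

Total step count: 27. Longest linear sequence: 23 steps (propane-1,3-diol, steps 5–10, then steps 11–27); the carvone branch is 21 steps.

The three steps most likely to fail:

Step 11 (aldol fragment union; hindered enolate, acid-sensitive epoxy aldehyde, diastereoselectivity). The fallback sets out from 5 and comes back at 16. Ketone 5 is deprotonated with LiN(iPr)2 and silylated with Me3SiCl to the trimethylsilyl enol ether F1. F1 is brominated with N-bromosuccinimide at −78 °C to the α-bromo ketone F2. F2 and aldehyde 13 are then added to CrCl2 (LiI cat.) in THF; this chromium Reformatsky reaction forms a chromium enolate under neutral conditions that leave the epoxide alone and adds to aldehydes anti-selectively, giving 16.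

Step 21 (seven-membered lactone by epoxide opening; possible rearrangement or elimination of the tertiary epoxide). The fallback sets out from 28 and comes back at 30. Acid 28 is hydrolysed with dilute HClO4 in THF/H2O at 0 °C, where water opens the epoxide at the tertiary C3 with inversion, to the 3,4-dihydroxy acid F3. The secondary C4 hydroxyl is acylated selectively with octanoyl chloride/pyridine (the mixed anhydride is hydrolysed on work-up) to the 4-O-octanoyl hydroxy acid F4. The lactone is then closed on the tertiary C3 hydroxyl by Yamaguchi lactonisation (2,4,6-trichlorobenzoyl chloride, Et3N; DMAP, toluene, 80 °C, high dilution) to give 30.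

Step 25 (nine-membered ring closure; C6 configuration). The fallback sets out from 32 and comes back at 33. If the cyclisation gives mainly or partly the wrong carbinol, the 6-epi alcohol F5 (or the epimer mixture) is oxidised with MnO2 to the cross-conjugated C6 enone F6. F6 is reduced with catecholborane and (S)-2-methyl-CBS-oxazaborolidine in toluene at −78 °C; with the alkenyl group as the large substituent this reagent-controlled reduction gives the 6R alcohol 33.

## Further compounds

F1 | step 11 | trimethylsilyl enol ether of 5 (C10–OSiMe3, C10=C1) | C=C(C)[C@@H]1CC[C@@](C)(O[Si](CC)(CC)CC)C(O[Si](C)(C)C)=C1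
F2 | step 11 | α-bromo ketone of 5 (bromine on C1, epimers) | C=C(C)[C@@H]1CC[C@@](C)(O[Si](CC)(CC)CC)C(=O)C1Br
F3 | step 21 | 3,4-dihydroxy acid (3-OH and 4-OH configured as in the target) | C=C(OS(=O)(=O)C(F)(F)F)C[C@@H]1O[C@H]([C@@](C)(O)[C@H](O)CCOCc3ccc(OC)cc3)[C@H]4[C@@H](CC[C@@](C)(O[Si](CC)(CC)CC)[C@H]41)[C@@H](C)C(=O)O
F4 | step 21 | 4-O-octanoyl 3-hydroxy acid | C=C(OS(=O)(=O)C(F)(F)F)C[C@@H]1O[C@H]([C@@](C)(O)[C@H](OC(=O)CCCCCCC)CCOCc3ccc(OC)cc3)[C@H]4[C@@H](CC[C@@](C)(O[Si](CC)(CC)CC)[C@H]41)[C@@H](C)C(=O)O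
F5 | step 25 | 6-epi alcohol of 33 (6S) | C=C1C[C@@H]2O[C@H]3[C@H]4[C@@H](CC[C@@](C)(O[Si](CC)(CC)CC)[C@H]42)[C@@H](C)C(=O)O[C@@]3(C)[C@H](OC(=O)CCCCCCC)C[C@@H]1O
F6 | step 25 | C6 enone (6-oxo, 7-methylene) | C=C1C[C@@H]2O[C@H]3[C@H]4[C@@H](CC[C@@](C)(O[Si](CC)(CC)CC)[C@H]42)[C@@H](C)C(=O)O[C@@]3(C)[C@H](OC(=O)CCCCCCC)CC1=O
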